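Conventions: the decalin uses drimane numbering (C11 is the CH2 link, C12 the methyl on C8, and C4 carries a CH3 and the carboxyl carbon). β means the face of the C10 methyl. The C7 ring is C1'(CH3)=C2'–C3'(OH)–C4'(C11, O)–C5'(O)–C6'(OH).

The oxazaborolidinium catalyst of step 8 must send cyclopentadiene to the quinone face that later carries the two hydroxyls. Both enantiomers of the precatalyst are equally available, and one calibration run settles the choice.

## Retrosynthetic overview

1. Target 19 comes from 1,2-reduction and retro-Diels–Alder of a cyclopentadiene-caged epoxy ketone 17. The cage provides site and face control for the oxirane and for C3'.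
2. Cage 17 comes from the drimenylmethyl-toluquinone acid 13, and 13 from the bicyclic diol 7 by C3 deoxygenation, alkene shift and oxidation.
3. Key step: diol 7 comes from the acyclic Sharpless epoxy alcohol 6. A Ti(III) radical cascade forms C4–C5 and C9–C10, so rings A and B close together. No cation forms, so the electron-rich arene is not alkylated.
4. Epoxy alcohol 6 comes from farnesyl arene 4, and 4 from aryl bromide 1 and farnesyl bromide 2.
5. Ring order: the arene is bought, then A and B form together, then the temporary norbornene cage, then the oxirane, and finally the cage is removed.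

## Route

Step 1
Reactants: 1 1-bromo-2,5-dimethoxy-4-methylbenzene; 2 (2E,6E)-farnesyl bromide
Product: 4 1-[(2E,6E)-farnesyl]-2,5-dimethoxy-4-methylbenzene, via aryllithium 3 (not isolated)
Conditions: n-BuLi, THF, −78 °C; CuI (10 mol %), then 2, −78 °C to rt
Reagents that add atoms: none
Why: Halogen–lithium exchange followed by copper-assisted SN2 allylation at the primary allylic bromide keeps both E-alkenes and creates no stereocentre.

Step 2
Reactants: 4 farnesyl arene
Product: 5 (2E,6E,10E)-12-(2,5-dimethoxy-4-methylphenyl)-2,6,10-trimethyldodeca-2,6,10-trien-1-ol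
Conditions: SeO2 (0.3 equiv), t-BuOOH, salicylic acid (cat.), CH2Cl2, 0 °C, stopped at partial conversion with 4 recycled
Reagents that add atoms: tert-butyl hydroperoxide, CC(C)(C)OO
Why: Catalytic SeO2 allylic oxidation (ene reaction then [2,3]-shift) prefers the terminal isopropylidene and always its (E)-methyl group, so the (E)-allylic alcohol forms and no stereocentre arises.

Step 3
Reactants: 5 (E)-allylic alcohol
Product: 6 [(2S,3S)-3-[(3E,7E)-9-(2,5-dimethoxy-4-methylphenyl)-3,7-dimethylnona-3,7-dienyl]-2-methyloxiran-2-yl]methanol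
Conditions: Ti(OiPr)4 (10 mol %), L-(+)-DET (12 mol %), t-BuOOH, 4 Å MS, CH2Cl2, −20 °C
Reagents that add atoms: tert-butyl hydroperoxide, CC(C)(C)OO
Why: Katsuki–Sharpless asymmetric epoxidation touches only the allylic-alcohol alkene, and L-(+)-DET gives the (2S,3S)-epoxide, which stores the absolute information at C3 (3S).

Step 4 (key step)
Reactants: 6 epoxy alcohol
Product: 7 bicyclic diol (trans-decalin with 3β-OH, 4α-CH2OH, 4β-CH3, 5α-H, 10β-CH3, 9β-CH2Ar, 9α-H and 8(12)-exomethylene)
Conditions: Cp2TiCl2 (2.5 equiv), Mn dust, degassed THF, rt, slow addition of 6 (0.01 M); then H2O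
Reagents that add atoms: none
Why: Titanocene(III) homolytic epoxide opening (Nugent–RajanBabu type epoxypolyene cyclisation) gives the tertiary C4 radical, which runs a 6-endo/6-endo chair–chair cascade and ends by titanium-mediated β-hydride loss to the exocyclic alkene; the equatorial C3–OTi fixes the sense of folding, the two E-alkenes give 5α-H, 10β-CH3 and 9β-CH2Ar, and the bulky CH2OTi arm takes the equatorial 4α site away from the axial C10 methyl.

Step 5
Reactants: 7 bicyclic diol
Product: 10 3-deoxy primary alcohol (4α-CH2OH, 8(12)-ene), via cyclic thionocarbonate 8 (not isolated), via stannyl thiolcarbonate 9 (not isolated)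
Conditions: 1,1'-thiocarbonyldiimidazole, DMAP (cat.), PhMe, 90 °C; then Bu3SnH, AIBN (cat.), reflux; then H2O–THF, rt
Reagents that add atoms: none
Why: Barton–McCombie deoxygenation through the cyclic thionocarbonate of the 1,3-diol fragments towards the secondary C3 radical rather than the primary one, so C3 becomes CH2, the primary alcohol is released on hydrolysis, and C4, C5, C9 and C10 are untouched.

Step 6
Reactants: 10 exocyclic alkene
Product: 11 Δ7 primary alcohol (drim-7-ene, 4α-CH2OH)
Conditions: Co(salen-tBu,tBu)Cl (5 mol %), PhSiH3 (10 mol %), benzene, rt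
Reagents that add atoms: none
Why: Cobalt-hydride MHAT alkene isomerisation puts H• reversibly on the 1,1-disubstituted alkene only, and the C8 radical loses the accessible C7–H rather than the shielded C9–H, which funnels material to the inert trisubstituted Δ7 alkene with no cation that could alkylate the arene.

Step 7
Reactants: 11 Δ7 primary alcohol
Product: 13 2-methyl-5-(drimenylmethyl)-1,4-benzoquinone 4α-carboxylic acid, via carboxylic acid 12 (not isolated)
Conditions: AZADO (5 mol %), PhI(OAc)2 (2.3 equiv), MeCN–H2O, rt; then (NH4)2Ce(NO3)6 (2.5 equiv), 0 °C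
Reagents that add atoms: water, O
Why: Oxoammonium-catalysed oxidation takes the neopentyl alcohol through the aldehyde hydrate to the acid, and CAN oxidative demethylation then gives the p-quinone in the same aqueous acetonitrile, with the hindered Δ7 alkene and all stereocentres untouched.

Step 8
Reactants: 13 quinone acid; 14 cyclopentadiene (cracked from commercial dicyclopentadiene)
Product: 15 endo cage adduct (4a-methyl-7-(drimenylmethyl)-1,4,4a,8a-tetrahydro-1,4-methanonaphthalene-5,8-dione; 1'-CH3 and 2'-H cis on the convex face)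
Conditions: o-tolyl-diphenylprolinol oxazaborolidine·Tf2NH (20 mol %, enantiomer chosen for the configuration of 15), CH2Cl2, −78 °C
Reagents that add atoms: none
Why: In this enantioselective oxazaborolidinium-catalysed Diels–Alder reaction the diene takes the quinone C=C bearing the small methyl rather than the one bearing the drimenylmethyl group, adds endo, and the catalyst rather than the remote decalin chooses the quinone face, which sets the four centres of the temporary cage.

Step 9
Reactants: 15 cage adduct
Product: 17 cage epoxy hydroxy ketone (4',5'-oxirane on the convex face, 3'-OH on the concave face, 6'-ketone kept), via epoxy dione cage 16 (not isolated)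
Conditions: t-BuOOH (decane), DBU (2.5 equiv), CH2Cl2, 0 °C; then MeOH, NaBH4 (1.0 equiv), −78 °C
Reagents that add atoms: tert-butyl hydroperoxide, CC(C)(C)OO
Why: Weitz–Scheffer nucleophilic epoxidation can reach only the remaining enedione C=C and only from the convex face (setting C4' and C5'), and borohydride also attacks from that face and reduces C3'=O first because C6'=O lies next to the angular methyl, so the 3'-OH ends anti to the oxirane.

Step 10
Reactants: 17 cage epoxy hydroxy ketone
Product: 19 CNP0358222.2 (target), via hydroxy epoxy enone 18 (not isolated)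
Conditions: Ph2O, 200 °C, N2 stream, 20 min; cool; then THF–MeOH, CeCl3·7H2O, NaBH4, −78 °C
Reagents that add atoms: none
Why: Retro-Diels–Alder thermolysis is driven by release of the conjugated enone and of volatile cyclopentadiene, and Luche 1,2-reduction then delivers hydride to C6' from the oxirane face because the other face carries the 3'-oxygen and the 1,3-related drimenylmethyl group, giving the cis-1,4-diol anti to the epoxide.

## Compound list

1 | 1-bromo-2,5-dimethoxy-4-methylbenzene | COc1cc(Br)c(OC)cc1C | starting material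
2 | (2E,6E)-farnesyl bromide | CC(C)=CCC/C(C)=C/CC/C(C)=C/CBr | starting material
3 | (2,5-dimethoxy-4-methylphenyl)lithium | COc1cc([Li])c(OC)cc1C | intermediate
4 | farnesyl arene | COc1cc(C/C=C(C)/CC/C=C(C)/CCC=C(C)C)c(OC)cc1C | intermediate
5 | terminal (E)-allylic alcohol | COc1cc(C/C=C(C)/CC/C=C(C)/CC/C=C(C)/CO)c(OC)cc1C | intermediate
6 | (2S,3S)-epoxy alcohol | COc1cc(C/C=C(C)/CC/C=C(C)/CC[C@@H]2O[C@@]2(C)CO)c(OC)cc1C | intermediate
7 | bicyclic 3β,4α-CH2OH diol, 8(12)-ene | COc1cc(C[C@H]2C(=C)CC[C@@H]3[C@]2(C)CC[C@H](O)[C@@]3(C)CO)c(OC)cc1C | intermediate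
8 | cyclic thionocarbonate of 7 | COc1cc(C[C@H]2C(=C)CC[C@@H]3[C@]2(C)CC[C@@H]4OC(=S)OC[C@@]34C)c(OC)cc1C | intermediate
9 | O-alkyl S-tributylstannyl thiolcarbonate (C3 = CH2) | COc1cc(C[C@H]2C(=C)CC[C@@H]3[C@]2(C)CCC[C@@]3(C)COC(=O)S[Sn](CCCC)(CCCC)CCCC)c(OC)cc1C | intermediate
10 | 3-deoxy primary alcohol, 8(12)-ene | COc1cc(C[C@H]2C(=C)CC[C@@H]3[C@]2(C)CCC[C@@]3(C)CO)c(OC)cc1C | intermediate
11 | Δ7 primary alcohol | COc1cc(C[C@H]2C(C)=CC[C@@H]3[C@]2(C)CCC[C@@]3(C)CO)c(OC)cc1C | intermediate
12 | Δ7 4α-carboxylic acid, arene still dimethyl ether | COc1cc(C[C@H]2C(C)=CC[C@@H]3[C@]2(C)CCC[C@@]3(C)C(=O)O)c(OC)cc1C | intermediate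
13 | quinone acid | CC1=CC(=O)C(C[C@H]2C(C)=CC[C@@H]3[C@]2(C)CCC[C@@]3(C)C(=O)O)=CC1=O | intermediate
14 | cyclopentadiene | C1C=CC=C1 | starting material
15 | endo cage adduct | C[C@@]12C(=O)C=C(C[C@H]3C(C)=CC[C@@H]4[C@]3(C)CCC[C@@]4(C)C(=O)O)C(=O)[C@@H]1[C@@H]1C=C[C@H]2C1 | intermediate
16 | cage epoxy dione | C[C@@]12C(=O)[C@H]3O[C@@]3(C[C@H]4C(C)=CC[C@@H]5[C@]4(C)CCC[C@@]5(C)C(=O)O)C(=O)[C@@H]1[C@@H]1C=C[C@H]2C1 | intermediate
17 | cage epoxy hydroxy ketone | C[C@@]12C(=O)[C@H]3O[C@@]3(C[C@H]4C(C)=CC[C@@H]5[C@]4(C)CCC[C@@]5(C)C(=O)O)[C@H](O)[C@@H]1[C@@H]1C=C[C@H]2C1 | intermediate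
18 | 3'-hydroxy-4',5'-epoxy enone | CC1=C[C@@H](O)[C@]2(C[C@H]3C(C)=CC[C@@H]4[C@]3(C)CCC[C@@]4(C)C(=O)O)O[C@@H]2C1=O | intermediate
19 | CNP0358222.2 | CC1=C[C@@H](O)[C@]2(C[C@H]3C(C)=CC[C@@H]4[C@]3(C)CCC[C@@]4(C)C(=O)O)O[C@@H]2[C@H]1O | target

## Step count and risks

Total steps: 10. Longest linear sequence: 10.

**Step 4.** The risks are the yield of the double 6-endo cascade and the 4α/4β ratio at the planar C4 radical. The fallback sets out from 6 and comes back at 7.
- The primary alcohol is silylated (TBDPSCl, imidazole) to the epoxy silyl ether F1. A covalently bound, very large group then steers C4, instead of a titanium alkoxide formed in situ.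
- F1 is cyclised under the titanium-catalytic regime (Cp2TiCl2 20 mol %, Mn, TMSCl/collidine) to the bicyclic silyl ether F2.
- TBAF removes silicon and gives 7.

**Step 9.** The risk is stopping at mono-reduction and choosing C3' over C6'. The fallback sets out from 16, which is isolated after the epoxidation, and comes back at 19.
- 16 is thermolysed first to the free epoxyquinone F3.
- Both ketones are then reduced under reagent control with (S)-Me-CBS and catecholborane.
- The larger flanks are C4' at C3'=O and C1' at C6'=O, and for both carbonyls this directs hydride to the oxirane face.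

**Step 10.** The risk is the facial selectivity of the last hydride addition. The fallback sets out from 17 and comes back at 19.
- The second ketone is reduced while the cage is still in place (DIBAL-H, convex-face attack) to the cage diol F4. The cage, not the substrate conformation, then sets C6'.
- Cyclopentadiene is expelled by flash vacuum pyrolysis at about 500 °C.

## Further compounds

F1 | step 4 | TBDPS ether of epoxy alcohol 6 | COc1cc(C/C=C(C)/CC/C=C(C)/CC[C@@H]2O[C@@]2(C)CO[Si](c2ccccc2)(c2ccccc2)C(C)(C)C)c(OC)cc1C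
F2 | step 4 | bicyclic 3β-ol with 4α-CH2OTBDPS, 8(12)-ene | COc1cc(C[C@H]2C(=C)CC[C@@H]3[C@]2(C)CC[C@H](O)[C@@]3(C)CO[Si](c2ccccc2)(c2ccccc2)C(C)(C)C)c(OC)cc1C
F3 | step 9 | 4',5'-epoxyquinone acid | CC1=CC(=O)[C@]2(C[C@H]3C(C)=CC[C@@H]4[C@]3(C)CCC[C@@]4(C)C(=O)O)O[C@@H]2C1=O
F4 | step 10 | cage epoxy diol | C[C@@]12[C@H](O)[C@H]3O[C@@]3(C[C@H]4C(C)=CC[C@@H]5[C@]4(C)CCC[C@@]5(C)C(=O)O)[C@H](O)[C@@H]1[C@@H]1C=C[C@H]2C1
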